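Remark on the chemistry: the target has no stereocentre and no stereogenic axis (rings A and F are symmetric about their biaryl axes), so no configuration has to be set. The ring and atom labels defined in the first section are used throughout.

## Structural features

The target (C36H26O19) is an achiral hexameric phlorotannin: six benzene rings A to F carrying sixteen free phenolic OH groups, joined by three diaryl ether oxygens and two biaryl C–C bonds. Central ring C carries three neighbouring aryloxy groups, at C1 (to B5 of ring B), at C6 (to E1 of the 3,4,5-trihydroxyphenyl ring E) and at C5 (to D5 of ring D), and a free OH at C3; the two arms are identical, so the constitution has a mirror plane through C3, C6 and ring E. Ring B (and ring D, numbered the same way) is a fully differentiated phloroglucinol: OH at B2, B4 and B6, H at B3, the ether oxygen at B5 and the 2,4,6-trihydroxyphenyl ring A (ring F on ring D) bonded A1–B1. The free polyphenol is sensitive to air and base, so every oxygen has to travel masked until the last step, and the ketenes and the silyl ynol ether used on the way are sensitive to moisture. The real difficulty sits on rings B and D, each of which carries two congested linkages side by side: the C1–O–B5 ether joins a ring C carbon that has an ortho aryloxy group to a carbon with two ortho oxygens, and the B1–A1 bond is a biaryl with four ortho oxygens between two very electron-rich rings. The feature the key step exploits is the sequence around ring B: O (B6), aryl (B1), O (B2), H (B3), O (B4), O (B5). This is the pattern delivered when a four-carbon vinylketene (B3–B4–B5–B6, ketene carbonyl = B6, alkoxy on B4, aryloxy on B5) combines with a two-carbon ynol ether (B1–B2, aryl on B1, oxygen on B2), so rings B and D can be built with the ether oxygen and ring A already attached.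

## Logic of the disconnections

23 ⇒ 22 ⇒ 21. No skeletal bond is cut; ten O–CH3, two O–CH2CH3 and two O–Si bonds are put back. The free hexadecaphenol cannot pass through ketene chemistry, and simple alkyl ethers are the only masks compatible with steps 2 to 10. The demand on the forward steps is exhaustive dealkylation that leaves three diaryl ethers and two biaryl bonds intact.

21 ⇒ 17 + 5 (key). In ring B the bonds B1–B6 and B2–B3 are cut, and likewise in ring D. The remaining four-carbon unit B3–B4–B5–B6 is folded back into the cyclobutenone of 17 by joining B3 to B6. Rings B and D carry both hard linkages, so making the rings removes the need for either hindered coupling. In one sentence: rings B and D are not coupled to their neighbours but grown, by a twofold cyclobutenone/siloxyalkyne benzannulation of 17 with 5. The gain is that hexaaryl 21 falls to 17, which has only rings C and E, and to the single-ring alkyne 5. The demand is a regiospecific [2+2] of 18 with 5, clean passage through 19 and 20, and complete reaction on both arms.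

17 ⇒ 15 ⇒ 14. In each cyclobutenone the bonds between carbons 1 and 2 and between carbons 3 and 4 are cut (ketene plus ynol ether [2+2]; the two-carbon partner is the ynol ether reagent of step 9), and the acyl chlorides are taken back to carboxylic acids. This converts an aryl–O–aryl problem into an aryloxyacetic acid. The demand is that each ketene unit of 16 is trapped faster than it oligomerizes, and that 15 is made without a Lewis acid because ring C is very electron-rich.

14 ⇒ 13. The two O–CH2 bonds are cut; the two-carbon acid units come from the haloacetic acid reagent of step 7. The C1 and C5 oxygens of ring C are then bonded to sp3 carbon by SN2 instead of to a hindered aryl carbon. The forward step needs only a double alkylation of two equivalent phenols.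

13 ⇒ 12 ⇒ 10 + 11. The O–E1 bond is cut. This is the only diaryl ether made by coupling, and it is the easy one: E1 has two ortho hydrogens, so only 10 is hindered. The flanking oxygens of 10 must carry masks that come off without touching methyl ethers, to release 13.

10 ⇒ 7 ⇒ 6. The C6–O bond of ring C is cut back to C–H. The forward sequence is directed metalation between the two acetal oxygens (8), borylation (9) and oxidation. The demand is selectivity for the position between the two acetal ethers over the two positions between an acetal ether and the methoxy group.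

5 ⇒ 2 ⇒ 1. The O–Si bond and the O–C(sp) bond are cut (oxygen transfer to acetylide 3 gives ynolate 4), then the alkyne carbon is removed (one-carbon homologation of 1). The demand is silylation of 4 on oxygen, not on carbon.

## Other disconnections considered

Alternative 1: the route drawn first. The cut is at the two ring C–O–arm ether bonds and the two biaryl bonds. Forward, a Suzuki coupling (Pd(OAc)2, SPhos) builds the arm phenol A1, and a twofold Ullmann etherification (CuI) of A1 with the central dibromide A2 gives the hexadecamethyl ether A3, which is then demethylated. Each Ullmann event must join a phenol with two ortho methoxy groups to a bromide carbon with an ortho aryloxy group, and the second event occurs beside two aryloxy groups. Copper phenoxide couplings slow sharply when both partners are ortho-substituted, so reduction of the electron-rich C–Br bond should compete. A1 itself needs a Suzuki coupling that forms a biaryl with four ortho substituents from a boron partner with two ortho methoxy groups, a class prone to protodeboronation. That makes four hindered couplings, against one ring-forming operation in the chosen plan.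

Alternative 2: the same two ether bonds cut at the quinone oxidation level. Forward, two molecules of A1 and 2,6-dichloro-1,4-benzoquinone A5 are joined in a three-component, twofold addition–elimination to give the bis(aryloxy)quinone A4. Reduction, differentiation of the two OH groups and arylation of the hindered one with ring E follow. The union needs no metal and tolerates ortho substitution, but the plan still needs the hindered Suzuki coupling to A1. The electron-rich phenoxide of A1 is also a plausible one-electron reductant towards a haloquinone. The last ether would have to be formed at an OH flanked by two hexamethoxybiphenylyloxy groups, the most hindered site of the molecule. The chosen plan attaches ring E first, at an unhindered stage, and never forms an arm ether by coupling.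

Alternative 3: ring construction of the terminal rings A and F. The cut is inside rings A and F. Forward, a twofold Danheiser benzannulation of the bis(siloxyalkyne) A6 with 3-ethoxycyclobut-2-en-1-one A7 gives the two outer phloroglucinol rings. This removes only the biaryl problem. The two hindered arm ethers and the fully substituted rings B and D must already be present in A6 and would come from the couplings of Alternative 1. A6 also needs two ynol ethers installed late at carbons flanked by two methoxy groups. In the chosen plan the same reaction class solves the ether and the biaryl together, because the ring created is B (and D), not A (and F).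

Key step: step 10

## Steps

Step 1
Reactants: 1 2,4,6-trimethoxybenzaldehyde
Product: 2 2-ethynyl-1,3,5-trimethoxybenzene
Conditions: Ohira–Bestmann reagent (1.5 equiv), K2CO3, MeOH, rt
Reagents that add atoms: Ohira–Bestmann reagent [dimethyl (1-diazo-2-oxopropyl)phosphonate], CC(=O)C(=[N+]=[N-])P(=O)(OC)OC
Why: Seyferth–Gilbert homologation in the Ohira–Bestmann form: methanolysis of the reagent releases the anion of dimethyl (diazomethyl)phosphonate, which adds to the aldehyde; loss of dimethyl phosphate and N2 and a 1,2-hydride shift of the alkylidene carbene should give the terminal alkyne, and the mild base leaves the aryl methyl ethers untouched.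

Step 2
Reactants: 2 2-ethynyl-1,3,5-trimethoxybenzene
Product: 5 triisopropyl{[(2,4,6-trimethoxyphenyl)ethynyl]oxy}silane, via lithium acetylide 3 (not isolated), via lithium ynolate 4 (not isolated)
Conditions: LiN(SiMe3)2, THF, −78 °C; LiOOtBu (from tBuOOH + LiN(SiMe3)2), −78 → 0 °C; iPr3SiOTf, −78 → 0 °C
Reagents that add atoms: tert-butyl hydroperoxide, CC(C)(C)OO; triisopropylsilyl trifluoromethanesulfonate, CC(C)[Si](C(C)C)(C(C)C)OS(=O)(=O)C(F)(F)F
Why: Oxidation of a lithium acetylide by lithium tert-butyl peroxide (electrophilic oxygen transfer with loss of tert-butoxide) is the known route to lithium ynolates, and the bulky silyl triflate should silylate on oxygen to give the siloxyalkyne; the alkyne C–H is far more acidic than any ring C–H, so ring metalation should not compete.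

Step 3
Reactants: 6 5-methoxybenzene-1,3-diol
Product: 7 1-methoxy-3,5-bis(methoxymethoxy)benzene
Conditions: MeOCH2Cl (2.5 equiv), iPr2NEt, CH2Cl2, 0 °C → rt
Reagents that add atoms: chloromethyl methyl ether, COCCl
Why: Standard acetal protection of both phenols; the methoxymethyl groups serve next as the stronger directing groups and later come off under conditions that spare methyl ethers.

Step 4
Reactants: 7 1-methoxy-3,5-bis(methoxymethoxy)benzene
Product: 10 4-methoxy-2,6-bis(methoxymethoxy)phenol, via aryllithium 8 (not isolated), via dimethyl arylboronate 9 (not isolated)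
Conditions: n-BuLi, THF, 0 °C; B(OMe)3, −78 °C → rt; H2O2, aq NaOH, 0 °C
Reagents that add atoms: hydrogen peroxide, OO
Why: Directed ortho metalation should occur at the position chelated by two methoxymethoxy groups in preference to the positions between one such group and the weaker methoxy director; borylation and peroxide oxidation (1,2-aryl shift from boron to oxygen) then install the C6 oxygen of ring C.

Step 5
Reactants: 10 4-methoxy-2,6-bis(methoxymethoxy)phenol; 11 5-iodo-1,2,3-trimethoxybenzene
Product: 12 1,2,3-trimethoxy-5-[4-methoxy-2,6-bis(methoxymethoxy)phenoxy]benzene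
Conditions: CuI (10 mol %), picolinic acid (20 mol %), K3PO4, DMSO, 90 °C, Ar
Reagents that add atoms: none
Why: Ullmann diaryl ether synthesis with the CuI/picolinic acid system, which accepts phenols with two ortho substituents; the iodide carbon E1 has two ortho hydrogens, so only one partner is hindered, and the acetal ethers are stable to base.

Step 6
Reactants: 12 1,2,3-trimethoxy-5-[4-methoxy-2,6-bis(methoxymethoxy)phenoxy]benzene
Product: 13 5-methoxy-2-(3,4,5-trimethoxyphenoxy)benzene-1,3-diol
Conditions: HCl (conc., cat.), MeOH, 50 °C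
Reagents that add atoms: none
Why: Acid-catalysed acetal exchange should transfer both methoxymethyl groups to methanol; aryl methyl ethers and the diaryl ether are inert under these conditions.

Step 7
Reactants: 13 5-methoxy-2-(3,4,5-trimethoxyphenoxy)benzene-1,3-diol
Product: 14 2,2'-{[5-methoxy-2-(3,4,5-trimethoxyphenoxy)-1,3-phenylene]bis(oxy)}diacetic acid
Conditions: ClCH2CO2H (3 equiv), NaOH (7 equiv), H2O/1,4-dioxane, 90 °C, Ar; then aq HCl
Reagents that add atoms: chloroacetic acid, OC(=O)CCl
Why: Williamson etherification of both symmetry-equivalent phenoxides with chloroacetate, the classical aryloxyacetic acid synthesis, which gives the diacid directly on acidification; SN2 at the primary α-chloro carboxylate is insensitive to the ortho aryloxy group, the excess of reagent covers its slow hydrolysis, and lactonization is impossible because the neighbouring oxygen at C6 is already arylated.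

Step 8
Reactants: 14 2,2'-{[5-methoxy-2-(3,4,5-trimethoxyphenoxy)-1,3-phenylene]bis(oxy)}diacetic acid
Product: 15 2,2'-{[5-methoxy-2-(3,4,5-trimethoxyphenoxy)-1,3-phenylene]bis(oxy)}diacetyl dichloride
Conditions: (COCl)2 (3 equiv), DMF (1 mol %), CH2Cl2, 0 °C → rt; evaporation, crude product used directly
Reagents that add atoms: oxalyl chloride, ClC(=O)C(Cl)=O
Why: Acid chloride formation through the catalytic chloroiminium species; no Lewis acid is present, so intramolecular Friedel–Crafts acylation of electron-rich ring C should not occur, the catalyst loading is too low for ring formylation to matter, and the gaseous by-products leave on evaporation.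

Step 9
Reactants: 15 2,2'-{[5-methoxy-2-(3,4,5-trimethoxyphenoxy)-1,3-phenylene]bis(oxy)}diacetyl dichloride
Product: 17 4,4'-{[5-methoxy-2-(3,4,5-trimethoxyphenoxy)-1,3-phenylene]bis(oxy)}bis(3-ethoxycyclobut-2-en-1-one), via bis(aryloxyketene) 16 (not isolated)
Conditions: ethoxyethyne (6 equiv, solution in hexanes), Et3N (2.4 equiv, slow addition), CH2Cl2, 0 °C → rt
Reagents that add atoms: ethoxyethyne, CCOC#C
Why: Dehydrochlorination of each acyl chloride gives the aryloxyketene, and the ketene/ynol ether [2+2] cycloaddition is polarity-controlled (the CH terminus of ethoxyethyne attacks the ketene carbonyl carbon), placing ethoxy on carbon 3 and the aryloxy group on carbon 4 of both four-membered rings; the two new stereocentres (carbon 4 of each ring) form without control as a mixture of diastereomers, which does not matter because step 10 destroys both.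

Step 10
Reactants: 17 4,4'-{[5-methoxy-2-(3,4,5-trimethoxyphenoxy)-1,3-phenylene]bis(oxy)}bis(3-ethoxycyclobut-2-en-1-one); 5 triisopropyl{[(2,4,6-trimethoxyphenyl)ethynyl]oxy}silane
Product: 21 3,3''-{[5-methoxy-2-(3,4,5-trimethoxyphenoxy)-1,3-phenylene]bis(oxy)}bis{4-ethoxy-2',4',6'-trimethoxy-6-[(triisopropylsilyl)oxy]biphenyl-2-ol}, via bis(vinylketene) 18 (not isolated), via bis(vinylcyclobutenone) 19 (not isolated), via bis(dienylketene) 20 (not isolated)
Conditions: 5 (3 equiv), toluene, 80 °C, slow addition of 17; then 110 °C
Reagents that add atoms: none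
Why: Danheiser benzannulation of a cyclobutenone with a siloxyalkyne, run on both arms in one flask. Heating opens each cyclobutenone of 17 by a conrotatory 4π electrocyclic reaction, the aryloxy donor on carbon 4 rotating outward, to give vinylketene 18. The ketene C=C bond of 18 then adds to the electron-rich alkyne of 5 in a regiospecific [2+2] cycloaddition, the aryl-bearing nucleophilic alkyne carbon attacking the ketene carbonyl carbon (B6–B1 bond) and the silyloxy-bearing carbon closing onto the ketene α-carbon (B2–B3 bond), to give 19. Reversible 4π opening of 19 gives dienylketene 20, and the isomer with the ketene carbon cis to the ethoxyvinyl group closes ring B (and ring D) by a thermal disrotatory 6π electrocyclization between the ketene carbon B6 and the aryloxy-bearing terminus B5 (six-membered carbocycle), followed by keto–enol tautomerization to the phenol. The closest known reaction type is the benzannulation of cyclobutenones with trialkylsilyloxyalkynes to resorcinol monosilyl ethers, and oxygen substituents on carbons 3 and 4 of a cyclobutenone are known to ease its ring opening. No stereocentre is formed, and the two stereocentres of 17 are erased. The selectivity needed is regiochemical and is fixed by the polarization of the ynol ether: ring A must end between B6–OH and B2–OSi and the ring C oxygen between B6–OH and B4–OEt, which is the only outcome of the polarity-matched [2+2]. Chemoselectivity against ketene dimerization and against acylation of the new phenols by 18 should be secured by slow addition of 17 to an excess of 5 and by the two ortho substituents that shield each new OH.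

Step 11
Reactants: 21 3,3''-{[5-methoxy-2-(3,4,5-trimethoxyphenoxy)-1,3-phenylene]bis(oxy)}bis{4-ethoxy-2',4',6'-trimethoxy-6-[(triisopropylsilyl)oxy]biphenyl-2-ol}
Product: 22 3,3''-{[5-methoxy-2-(3,4,5-trimethoxyphenoxy)-1,3-phenylene]bis(oxy)}bis(4-ethoxy-2',4',6'-trimethoxybiphenyl-2,6-diol)
Conditions: Bu4NF (2.5 equiv), AcOH (2.5 equiv), THF, 0 °C, Ar
Reagents that add atoms: none
Why: Fluoride-mediated cleavage of the two aryl silyl ethers, driven by Si–F bond formation; the acetic acid buffer keeps the electron-rich phenols protonated and so less prone to air oxidation.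

Step 12
Reactants: 22 3,3''-{[5-methoxy-2-(3,4,5-trimethoxyphenoxy)-1,3-phenylene]bis(oxy)}bis(4-ethoxy-2',4',6'-trimethoxybiphenyl-2,6-diol)
Product: 23 target hexadecaphenol CNP0279880.0
Conditions: BBr3 (excess), CH2Cl2, −78 °C → rt; then H2O, Ar
Reagents that add atoms: none
Why: Lewis acid dealkylation of aryl alkyl ethers: BBr3 coordinates each ether oxygen and bromide attacks the methyl or ethyl carbon by SN2, so the ten methyl and two ethyl ethers should be cleaved, whereas the diaryl ether and biaryl bonds offer no sp3 carbon for substitution and should persist.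

## Compound list

1 | 2,4,6-trimethoxybenzaldehyde | COc1cc(OC)c(C=O)c(OC)c1 | starting material
2 | 2-ethynyl-1,3,5-trimethoxybenzene | COc1cc(OC)c(C#C)c(OC)c1 | intermediate
3 | lithium (2,4,6-trimethoxyphenyl)acetylide | COc1cc(OC)c(C#C[Li])c(OC)c1 | intermediate (not isolated)
4 | lithium 2-(2,4,6-trimethoxyphenyl)ethynolate | COc1cc(OC)c(C#C[O-])c(OC)c1.[Li+] | intermediate (not isolated)
5 | triisopropyl{[(2,4,6-trimethoxyphenyl)ethynyl]oxy}silane | COc1cc(OC)c(C#CO[Si](C(C)C)(C(C)C)C(C)C)c(OC)c1 | intermediate
6 | 5-methoxybenzene-1,3-diol | COc1cc(O)cc(O)c1 | starting material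
7 | 1-methoxy-3,5-bis(methoxymethoxy)benzene | COCOc1cc(OC)cc(OCOC)c1 | intermediate
8 | [4-methoxy-2,6-bis(methoxymethoxy)phenyl]lithium | [Li]c1c(OCOC)cc(OC)cc1OCOC | intermediate (not isolated)
9 | dimethyl [4-methoxy-2,6-bis(methoxymethoxy)phenyl]boronate | COCOc1cc(OC)cc(OCOC)c1B(OC)OC | intermediate (not isolated)
10 | 4-methoxy-2,6-bis(methoxymethoxy)phenol | COCOc1cc(OC)cc(OCOC)c1O | intermediate
11 | 5-iodo-1,2,3-trimethoxybenzene | COc1cc(I)cc(OC)c1OC | starting material
12 | 1,2,3-trimethoxy-5-[4-methoxy-2,6-bis(methoxymethoxy)phenoxy]benzene | COCOc1cc(OC)cc(OCOC)c1Oc1cc(OC)c(OC)c(OC)c1 | intermediate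
13 | 5-methoxy-2-(3,4,5-trimethoxyphenoxy)benzene-1,3-diol | COc1cc(O)c(Oc2cc(OC)c(OC)c(OC)c2)c(O)c1 | intermediate
14 | 2,2'-{[5-methoxy-2-(3,4,5-trimethoxyphenoxy)-1,3-phenylene]bis(oxy)}diacetic acid | OC(=O)COc1cc(OC)cc(OCC(=O)O)c1Oc1cc(OC)c(OC)c(OC)c1 | intermediate
15 | 2,2'-{[5-methoxy-2-(3,4,5-trimethoxyphenoxy)-1,3-phenylene]bis(oxy)}diacetyl dichloride | ClC(=O)COc1cc(OC)cc(OCC(Cl)=O)c1Oc1cc(OC)c(OC)c(OC)c1 | intermediate
16 | bis(aryloxyketene): 2,2'-{[5-methoxy-2-(3,4,5-trimethoxyphenoxy)-1,3-phenylene]bis(oxy)}bis(ethen-1-one) | O=C=COc1cc(OC)cc(OC=C=O)c1Oc1cc(OC)c(OC)c(OC)c1 | intermediate (not isolated)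
17 | 4,4'-{[5-methoxy-2-(3,4,5-trimethoxyphenoxy)-1,3-phenylene]bis(oxy)}bis(3-ethoxycyclobut-2-en-1-one), mixture of diastereomers at the two carbons 4 | CCOC1=CC(=O)C1Oc1cc(OC)cc(OC2C(=O)C=C2OCC)c1Oc1cc(OC)c(OC)c(OC)c1 | intermediate
18 | bis(vinylketene): each arm O=C=CH–C(OEt)=CH–O–ring C, aryloxy group trans to the ketene carbon | O=C=C/C(OCC)=C/Oc1cc(OC)cc(O/C=C(OCC)/C=C=O)c1Oc1cc(OC)c(OC)c(OC)c1 | intermediate (not isolated)
19 | bis(vinylcyclobutenone): each arm a 2-(2,4,6-trimethoxyphenyl)-3-(triisopropylsilyloxy)cyclobut-2-en-1-one bearing the 1-ethoxy-2-aryloxyvinyl group on carbon 4, mixture of diastereomers | O=C1C(c2c(OC)cc(OC)cc2OC)=C(O[Si](C(C)C)(C(C)C)C(C)C)C1/C(OCC)=C/Oc1cc(OC)cc(O/C=C(OCC)/C2C(=O)C(c3c(OC)cc(OC)cc3OC)=C2O[Si](C(C)C)(C(C)C)C(C)C)c1Oc1cc(OC)c(OC)c(OC)c1 | intermediate (not isolated)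
20 | bis(dienylketene): each arm O=C=C(aryl)–C(OSi)=CH–C(OEt)=CH–O–ring C, ketene carbon cis to the ethoxyvinyl group | O=C=C(c2c(OC)cc(OC)cc2OC)/C(O[Si](C(C)C)(C(C)C)C(C)C)=C\C(OCC)=C\Oc1cc(OC)cc(O/C=C(OCC)/C=C(O[Si](C(C)C)(C(C)C)C(C)C)\C(c3c(OC)cc(OC)cc3OC)=C=O)c1Oc1cc(OC)c(OC)c(OC)c1 | intermediate (not isolated)
21 | 3,3''-{[5-methoxy-2-(3,4,5-trimethoxyphenoxy)-1,3-phenylene]bis(oxy)}bis{4-ethoxy-2',4',6'-trimethoxy-6-[(triisopropylsilyl)oxy]biphenyl-2-ol} | CCOc1cc(O[Si](C(C)C)(C(C)C)C(C)C)c(-c2c(OC)cc(OC)cc2OC)c(O)c1Oc1cc(OC)cc(Oc2c(OCC)cc(O[Si](C(C)C)(C(C)C)C(C)C)c(-c3c(OC)cc(OC)cc3OC)c2O)c1Oc1cc(OC)c(OC)c(OC)c1 | intermediate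
22 | 3,3''-{[5-methoxy-2-(3,4,5-trimethoxyphenoxy)-1,3-phenylene]bis(oxy)}bis(4-ethoxy-2',4',6'-trimethoxybiphenyl-2,6-diol) | CCOc1cc(O)c(-c2c(OC)cc(OC)cc2OC)c(O)c1Oc1cc(OC)cc(Oc2c(OCC)cc(O)c(-c3c(OC)cc(OC)cc3OC)c2O)c1Oc1cc(OC)c(OC)c(OC)c1 | intermediate
23 | CNP0279880.0, hexadecaphenol | Oc1cc(O)c(-c2c(O)cc(O)c(Oc3cc(O)cc(Oc4c(O)cc(O)c(-c5c(O)cc(O)cc5O)c4O)c3Oc3cc(O)c(O)c(O)c3)c2O)c(O)c1 | target

## Step count and least certain steps

Total step count: 12. Longest linear sequence: 10 steps (steps 3 to 12, from 6); steps 1 and 2 are the side branch to 5.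

**Step 10 (key step).**
- What may go wrong: the second annulation may stall at the mono-annulated stage. The vinylketene may be diverted into dimerization or into acylation of phenols already formed. Siloxyalkyne 5 may rearrange thermally to a silylketene by a 1,3-silyl shift. The [2+2] may be slowed because the two ortho methoxy groups shield the alkyne.
- Fallback (from 15, returning at 23): reverse the order of the two cycloadditions, so that the hindered alkyne meets a small, reactive ketene at low temperature and the thermal annulation uses the smallest ynol ether. The bis(aryloxyketene) 16, generated from 15 as in step 9, is trapped with 5 in place of ethoxyethyne (Et3N, CH2Cl2, 0 °C). The ketene/siloxyalkyne [2+2] should give 4,4'-{[5-methoxy-2-(3,4,5-trimethoxyphenoxy)-1,3-phenylene]bis(oxy)}bis[3-(triisopropylsilyloxy)-2-(2,4,6-trimethoxyphenyl)cyclobut-2-en-1-one] F1. Heating F1 with an excess of ethoxyethyne in toluene in a sealed vessel at 80 to 100 °C should give, by the same benzannulation manifold, 3,3''-{[5-methoxy-2-(3,4,5-trimethoxyphenoxy)-1,3-phenylene]bis(oxy)}bis{6-ethoxy-2',4',6'-trimethoxy-2-[(triisopropylsilyl)oxy]biphenyl-4-ol} F2. This is the same skeleton with OH on B4, OEt on B2 and OSi on B6. Desilylation as in step 11 should give 3,3''-{[5-methoxy-2-(3,4,5-trimethoxyphenoxy)-1,3-phenylene]bis(oxy)}bis(6-ethoxy-2',4',6'-trimethoxybiphenyl-2,4-diol) F3, and dealkylation as in step 12 converges on 23.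

**Step 9.**
- What may go wrong: the aryloxyketene may oligomerize before it is trapped. The acid chloride may acylate electron-rich ring C intramolecularly at C2 or C4 (benzofuranone formation). The product may react further with excess ethoxyethyne, or its vinylogous ester may hydrolyse during purification.
- Fallback (from 13, returning at 21): reach vinylketene 18 without an aryloxyketene and without a cyclobutenone. Alkylation of 13 with commercial ethyl (E)-4-chloro-3-ethoxybut-2-enoate (CCOC(=O)/C=C(/OCC)CCl; K2CO3, DMF) should give diethyl (2E,2'E)-4,4'-{[5-methoxy-2-(3,4,5-trimethoxyphenoxy)-1,3-phenylene]bis(oxy)}bis(3-ethoxybut-2-enoate) F4. Saponification (aq LiOH) should give (2E,2'E)-4,4'-{[5-methoxy-2-(3,4,5-trimethoxyphenoxy)-1,3-phenylene]bis(oxy)}bis(3-ethoxybut-2-enoic acid) F5, and 1-chloro-N,N,2-trimethylprop-1-en-1-amine (CH2Cl2, 0 °C → rt) the (2E,2'E)-4,4'-{[5-methoxy-2-(3,4,5-trimethoxyphenoxy)-1,3-phenylene]bis(oxy)}bis(3-ethoxybut-2-enoyl chloride) F6. Slow addition of Et3N to F6 and 5 in toluene at 60 to 80 °C should effect 1,4-dehydrochlorination (γ-deprotonation) to the same bis(vinylketene) 18, which continues as in step 10 to 21.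

**Step 12.**
- What may go wrong: cleavage of the twelve alkyl ethers may be incomplete (the two ethyl ethers and the methoxy groups flanked by two substituents are slowest). The electron-rich biaryls may suffer acid-induced protodearylation. The free polyphenol may be lost to oxidation during isolation.
- Fallback (from 22, returning at 23): separate dealkylation from purification. The crude product of the BBr3 treatment is acetylated at once (Ac2O, pyridine) to the air-stable, chromatographable hexadecaacetate of 23 F7, and incompletely dealkylated fractions are separated and resubmitted. Deacetylation (NaOMe cat., MeOH, Ar; then acidic resin) then releases 23 under mild conditions.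

**Step 5.**
- What may go wrong: coupling of the doubly ortho-substituted phenoxide with an electron-rich iodide may be sluggish. The iodide may be reduced. The hydroquinone-type phenol 10 may be oxidized to a quinone by copper and traces of air.
- Fallback (from 11 and 10, returning at 12): metal-free arylation through trivalent iodine. Oxidation of 11 (mCPBA, TsOH, MeCN) and trapping with 1,3,5-trimethoxybenzene should give (3,4,5-trimethoxyphenyl)(2,4,6-trimethoxyphenyl)iodonium 4-methylbenzenesulfonate F8. The potassium phenoxide of 10 (t-BuOK, THF/toluene, rt to 50 °C) should then take over the 3,4,5-trimethoxyphenyl group by ligand coupling; the more electron-rich 2,4,6-trimethoxyphenyl group acts as the non-transferred ligand. This gives 12.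

## Further compounds

F1 | step 10 | 4,4'-{[5-methoxy-2-(3,4,5-trimethoxyphenoxy)-1,3-phenylene]bis(oxy)}bis[3-(triisopropylsilyloxy)-2-(2,4,6-trimethoxyphenyl)cyclobut-2-en-1-one], mixture of diastereomers | O=C1C(c2c(OC)cc(OC)cc2OC)=C(O[Si](C(C)C)(C(C)C)C(C)C)C1Oc1cc(OC)cc(OC2C(=O)C(c3c(OC)cc(OC)cc3OC)=C2O[Si](C(C)C)(C(C)C)C(C)C)c1Oc1cc(OC)c(OC)c(OC)c1
F2 | step 10 | 3,3''-{[5-methoxy-2-(3,4,5-trimethoxyphenoxy)-1,3-phenylene]bis(oxy)}bis{6-ethoxy-2',4',6'-trimethoxy-2-[(triisopropylsilyl)oxy]biphenyl-4-ol} | COc1cc(Oc2c(O)cc(OCC)c(-c3c(OC)cc(OC)cc3OC)c2O[Si](C(C)C)(C(C)C)C(C)C)c(Oc2cc(OC)c(OC)c(OC)c2)c(Oc2c(O)cc(OCC)c(-c3c(OC)cc(OC)cc3OC)c2O[Si](C(C)C)(C(C)C)C(C)C)c1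
F3 | step 10 | 3,3''-{[5-methoxy-2-(3,4,5-trimethoxyphenoxy)-1,3-phenylene]bis(oxy)}bis(6-ethoxy-2',4',6'-trimethoxybiphenyl-2,4-diol) | COc1cc(Oc2c(O)cc(OCC)c(-c3c(OC)cc(OC)cc3OC)c2O)c(Oc2cc(OC)c(OC)c(OC)c2)c(Oc2c(O)cc(OCC)c(-c3c(OC)cc(OC)cc3OC)c2O)c1
F4 | step 9 | diethyl (2E,2'E)-4,4'-{[5-methoxy-2-(3,4,5-trimethoxyphenoxy)-1,3-phenylene]bis(oxy)}bis(3-ethoxybut-2-enoate) | CCOC(=O)/C=C(/OCC)COc1cc(OC)cc(OC/C(OCC)=C\C(=O)OCC)c1Oc1cc(OC)c(OC)c(OC)c1
F5 | step 9 | (2E,2'E)-4,4'-{[5-methoxy-2-(3,4,5-trimethoxyphenoxy)-1,3-phenylene]bis(oxy)}bis(3-ethoxybut-2-enoic acid) | OC(=O)/C=C(/OCC)COc1cc(OC)cc(OC/C(OCC)=C\C(O)=O)c1Oc1cc(OC)c(OC)c(OC)c1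
F6 | step 9 | (2E,2'E)-4,4'-{[5-methoxy-2-(3,4,5-trimethoxyphenoxy)-1,3-phenylene]bis(oxy)}bis(3-ethoxybut-2-enoyl chloride) | ClC(=O)/C=C(/OCC)COc1cc(OC)cc(OC/C(OCC)=C\C(Cl)=O)c1Oc1cc(OC)c(OC)c(OC)c1
F7 | step 12 | hexadecaacetate of 23 | CC(=O)Oc1cc(OC(C)=O)c(-c2c(OC(C)=O)cc(OC(C)=O)c(Oc3cc(OC(C)=O)cc(Oc4c(OC(C)=O)cc(OC(C)=O)c(-c5c(OC(C)=O)cc(OC(C)=O)cc5OC(C)=O)c4OC(C)=O)c3Oc3cc(OC(C)=O)c(OC(C)=O)c(OC(C)=O)c3)c2OC(C)=O)c(OC(C)=O)c1
F8 | step 5 | (3,4,5-trimethoxyphenyl)(2,4,6-trimethoxyphenyl)iodonium 4-methylbenzenesulfonate | COc1cc(OC)c([I+]c2cc(OC)c(OC)c(OC)c2)c(OC)c1.Cc1ccc(S(=O)(=O)[O-])cc1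
A1 | alternative 1 | 2,2',4,4',6,6'-hexamethoxybiphenyl-3-ol | COc1cc(OC)c(-c2c(OC)cc(OC)c(O)c2OC)c(OC)c1
A2 | alternative 1 | 5-(2,6-dibromo-4-methoxyphenoxy)-1,2,3-trimethoxybenzene | COc1cc(Br)c(Oc2cc(OC)c(OC)c(OC)c2)c(Br)c1
A3 | alternative 1 | hexadecamethyl ether of 23 | COc1cc(OC)c(-c2c(OC)cc(OC)c(Oc3cc(OC)cc(Oc4c(OC)cc(OC)c(-c5c(OC)cc(OC)cc5OC)c4OC)c3Oc3cc(OC)c(OC)c(OC)c3)c2OC)c(OC)c1
A4 | alternative 2 | 2,6-bis[(2,2',4,4',6,6'-hexamethoxybiphenyl-3-yl)oxy]cyclohexa-2,5-diene-1,4-dione | O=C1C=C(Oc2c(OC)cc(OC)c(-c3c(OC)cc(OC)cc3OC)c2OC)C(=O)C(Oc2c(OC)cc(OC)c(-c3c(OC)cc(OC)cc3OC)c2OC)=C1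
A5 | alternative 2 | 2,6-dichloro-1,4-benzoquinone | O=C1C=C(Cl)C(=O)C(Cl)=C1
A6 | alternative 3 | bis(siloxyalkyne): 5-methoxy-2-(3,4,5-trimethoxyphenoxy)-1,3-bis{2,4,6-trimethoxy-3-[(triisopropylsilyloxy)ethynyl]phenoxy}benzene | COc1cc(Oc2c(OC)cc(OC)c(C#CO[Si](C(C)C)(C(C)C)C(C)C)c2OC)c(Oc2cc(OC)c(OC)c(OC)c2)c(Oc2c(OC)cc(OC)c(C#CO[Si](C(C)C)(C(C)C)C(C)C)c2OC)c1
A7 | alternative 3 | 3-ethoxycyclobut-2-en-1-one | CCOC1=CC(=O)C1
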